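## Retrosynthetic overview

1. Target ⇐ hydroxyl-directed (threo) epoxidation of the (21S)-allylic alcohol; (Z)-enal ⇐ oxidation and retro-oxa-Michael opening of a bicyclic tetrahydropyran that still carries C1 as CH2OH.
2. Side chain ⇐ B-alkyl Suzuki coupling of a C11 vinyl group with an (E)-vinyl iodide, made by an asymmetric vinylogous Mukaiyama aldol (sets C21) and Zr-catalysed carboalumination.
3. Key step: one Lewis-acid operation turns an acyclic (S,S)-vinyl epoxide / (Z)-trisubstituted alkene / primary alcohol into the cyclohexane (C6–C11 bond; sets C6, C10, C11) and a tetrahydropyran (O–C7).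
4. Acyclic precursor ⇐ tetrasubstituted epoxide from anti-carbomagnesiation, methylation and Sharpless epoxidation; trisubstituted alkene from two sequential stereodefined couplings of a 1,1-dibromoalkene.
5. Ring order: cyclohexane and tetrahydropyran together (step 12); tetrahydropyran reopened (step 21); oxirane last (step 23).

Locants used below: C1 formyl carbon, C2 enal α-carbon, C3–C5 hydroxypropyl arm (C3 = CH2OH), C6–C11 ring (C6 = CH, C7 = alkylidene carbon, C10 = carbinol, C11 = quaternary), C12–C23 side chain (C21 carbinol, C22/C23 oxirane).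

Assumption: 1, 3, 6, 22, 24 and 29 are bought; the propan-2-yl methine made in step 4 (the later C2) is carried as a 1:1 epimer mixture until it becomes sp2 in step 21.

## Route

Step 1
Reactants: 1 4-[(tert-butyldimethylsilyl)oxy]butanal
Product: 2 tert-butyl[(5,5-dibromopent-4-en-1-yl)oxy]dimethylsilane
Conditions: CBr4, PPh3, CH2Cl2, 0 °C
Reagents that add atoms: carbon tetrabromide, BrC(Br)(Br)Br
Why: Ramirez dibromo-olefination (first stage of the Corey–Fuchs sequence) of the aldehyde by the ylide Ph3P=CBr2 formed in the flask; no stereo element is created.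

Step 2
Reactants: 2 tert-butyl[(5,5-dibromopent-4-en-1-yl)oxy]dimethylsilane; 3 (4-bromobut-1-yn-1-yl)trimethylsilane
Product: 5 {[(4Z)-5-bromo-9-(trimethylsilyl)non-4-en-8-yn-1-yl]oxy}(tert-butyl)dimethylsilane, via organozinc bromide 4 (not isolated)
Conditions: 3, Zn dust, LiCl, THF, 50 °C; then 2, Pd(DPEphos)Cl2 (3 mol %), THF, 0 to 23 °C
Reagents that add atoms: none
Why: Negishi trans-selective monoalkylation of a 1,1-dibromoalkene: the C–Br bond trans to the alkyl chain reacts first, so the new chain (C8) ends up trans to the silyloxypropyl group and the remaining bromide cis to it (4Z).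

Step 3
Reactants: 5 (4Z)-bromo enyne; 6 prop-1-en-2-ylmagnesium bromide
Product: 7 tert-butyldimethyl{[(4Z)-5-(prop-1-en-2-yl)-9-(trimethylsilyl)non-4-en-8-yn-1-yl]oxy}silane
Conditions: Pd(PPh3)4 (3 mol %), THF, 0 to 23 °C
Reagents that add atoms: none
Why: Kumada–Corriu coupling of the alkenyl bromide with retention of geometry, which places the isopropenyl group cis to the silyloxypropyl chain (4Z).

Step 4
Reactants: 7 (4Z)-silyl dienyne
Product: 10 2-[(4Z)-1-[(tert-butyldimethylsilyl)oxy]non-4-en-8-yn-5-yl]propan-1-ol, via alkylborane 8 (not isolated), via silylalkyne alcohol 9 (not isolated)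
Conditions: 9-BBN dimer, THF, 0 to 23 °C; then 3 M NaOH, 30% H2O2, MeOH, 0 to 23 °C
Reagents that add atoms: hydrogen peroxide, OO
Why: anti-Markovnikov hydroboration–oxidation of the only 1,1-disubstituted alkene (the trisubstituted alkene and the silylalkyne do not react); the basic peroxide work-up also cleaves the alkynyl–silicon bond, and the new methine is formed without control (erased in step 21).

Step 5
Reactants: 10 enyne alcohol
Product: 11 (4Z)-1-[(tert-butyldimethylsilyl)oxy]-5-{1-[(tert-butyldimethylsilyl)oxy]propan-2-yl}non-4-en-8-yne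
Conditions: TBSCl, imidazole, DMF, 23 °C
Reagents that add atoms: tert-butyldimethylsilyl chloride, CC(C)(C)[Si](C)(C)Cl
Why: standard silylation of the primary alcohol so that only the C12 hydroxyl is oxidised in step 10.

Step 6
Reactants: 11 bis-silyl enyne
Product: 13 (6Z)-10-[(tert-butyldimethylsilyl)oxy]-6-{1-[(tert-butyldimethylsilyl)oxy]propan-2-yl}dec-6-en-2-yn-1-ol, via lithium acetylide 12 (not isolated)
Conditions: nBuLi, THF, −78 °C; then (CH2O)n, −78 to 23 °C
Reagents that add atoms: paraformaldehyde (as formaldehyde), C=O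
Why: acetylide addition to formaldehyde gives the 2-alkyn-1-ol needed for the directed carbometalation.

Step 7
Reactants: 13 propargylic alcohol
Product: 15 (2Z,6Z)-10-[(tert-butyldimethylsilyl)oxy]-6-{1-[(tert-butyldimethylsilyl)oxy]propan-2-yl}-3-iodo-2-methyldeca-2,6-dien-1-ol, via magnesium chelate 14 (not isolated)
Conditions: MeMgBr (4 equiv), CuI (15 mol %), THF, 0 to 23 °C; then I2, −78 to 0 °C
Reagents that add atoms: methylmagnesium bromide, C[Mg]Br; iodine, II
Why: CuI-catalysed anti-carbomagnesiation of a 2-alkyn-1-ol (Duboudin–Jousseaume) puts methyl on C11 and magnesium on C10 in a five-membered alkoxide chelate, and iodinolysis with retention gives the (2Z)-iodide (iodine cis to CH2OH).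

Step 8
Reactants: 15 (2Z)-alkenyl iodide
Product: 16 (2E,6Z)-10-[(tert-butyldimethylsilyl)oxy]-6-{1-[(tert-butyldimethylsilyl)oxy]propan-2-yl}-2,3-dimethyldeca-2,6-dien-1-ol
Conditions: MeZnCl (3 equiv), Pd(PPh3)4 (5 mol %), THF, 50 °C
Reagents that add atoms: methylzinc chloride, C[Zn]Cl
Why: Negishi coupling with retention replaces iodine by methyl, giving the tetrasubstituted (2E)-allylic alcohol (CH2OH trans to the C9 chain).

Step 9
Reactants: 16 (2E)-allylic alcohol
Product: 17 {(2S,3S)-3-[(3Z)-7-[(tert-butyldimethylsilyl)oxy]-3-{1-[(tert-butyldimethylsilyl)oxy]propan-2-yl}hept-3-en-1-yl]-2,3-dimethyloxiran-2-yl}methanol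
Conditions: Ti(OiPr)4 (10 mol %), L-(+)-diethyl tartrate (12 mol %), tBuOOH, 4 Å MS, CH2Cl2, −25 °C
Reagents that add atoms: tert-butyl hydroperoxide, CC(C)(C)OO
Why: Sharpless asymmetric epoxidation; with L-(+)-tartrate oxygen is delivered to the same face as for geraniol, giving the (2S,3S)-epoxy alcohol (the future C11 and C10), and the isolated trisubstituted alkene is untouched.

Step 10
Reactants: 17 (2S,3S)-epoxy alcohol
Product: 19 (2S,3S)-2-ethenyl-3-[(3Z)-7-[(tert-butyldimethylsilyl)oxy]-3-{1-[(tert-butyldimethylsilyl)oxy]propan-2-yl}hept-3-en-1-yl]-2,3-dimethyloxirane, via epoxy aldehyde 18 (not isolated)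
Conditions: (COCl)2, DMSO, CH2Cl2, −78 °C; Et3N; then Ph3P=CH2 (from Ph3PCH3Br and KN(SiMe3)2), THF, −78 to 0 °C
Reagents that add atoms: methyltriphenylphosphonium bromide, C[P+](c1ccccc1)(c1ccccc1)c1ccccc1.[Br-]
Why: one-pot Swern oxidation and Wittig methylenation; the aldehyde is non-enolisable, so both epoxide stereocentres are kept.

Step 11
Reactants: 19 bis-silyl vinyl epoxide
Product: 20 (4Z)-7-[(2S,3S)-3-ethenyl-2,3-dimethyloxiran-2-yl]-5-(1-hydroxypropan-2-yl)hept-4-en-1-ol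
Conditions: Bu4NF, THF, 0 to 23 °C
Reagents that add atoms: none
Why: fluoride desilylation under basic conditions that leave the acid-labile vinyl epoxide intact and free the C3 hydroxyl as the terminating nucleophile.

Step 12
Reactants: 20 vinyl epoxide diol
Product: 21 (4aS,5S,6S,8aS)-5-ethenyl-8a-(1-hydroxypropan-2-yl)-5,6-dimethyloctahydro-2H-chromen-6-ol
Conditions: BF3·OEt2 (0.3 equiv), CH2Cl2 (2 mM), −78 °C
Reagents that add atoms: none
Why: Proposed new method: BF3 ionises the allylic C11–O bond of the vinyl epoxide, the tethered (Z)-alkene attacks C11 through a chair-like six-membered transition state anti to the leaving oxygen (inversion at C11, retention at C10, C5 equatorial so C6 is set), and the tertiary C7 cation is captured anti by the C3 hydroxyl to give the trans-fused tetrahydropyran; the closest known reaction type is the epoxide-initiated cation–olefin (polyene) cyclisation with hydroxyl termination.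

Step 13
Reactants: 22 methyl 3-methylbut-2-enoate
Product: 23 tert-butyl[(1-methoxy-3-methylbuta-1,3-dien-1-yl)oxy]dimethylsilane
Conditions: LiN(iPr)2, THF, −78 °C; then TBSCl, DMPU, −78 to 23 °C
Reagents that add atoms: tert-butyldimethylsilyl chloride, CC(C)(C)[Si](C)(C)Cl
Why: γ-deprotonation of the senecioate and O-silylation give the silyl dienol ether for the vinylogous aldol.

Step 14
Reactants: 23 silyl dienol ether; 24 3-methylbut-2-enal
Product: 25 methyl (2E,5S)-5-hydroxy-3,7-dimethylocta-2,6-dienoate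
Conditions: SiCl4 (1.1 equiv), Denmark bis-phosphoramide (5 mol %, the enantiomer that exposes the Si face of the aldehyde), iPr2NEt (10 mol %), CH2Cl2, −78 °C
Reagents that add atoms: none
Why: Lewis-base-catalysed vinylogous Mukaiyama aldol (Denmark): γ-selective, (E)-enoate, and Si-face addition to the conjugated aldehyde sets the (5S) carbinol (the future C21).

Step 15
Reactants: 25 (5S)-hydroxy ester
Product: 26 methyl (2E,5S)-5-[(tert-butyldimethylsilyl)oxy]-3,7-dimethylocta-2,6-dienoate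
Conditions: TBSCl, imidazole, DMF, 23 °C
Reagents that add atoms: tert-butyldimethylsilyl chloride, CC(C)(C)[Si](C)(C)Cl
Why: silylation of the secondary allylic alcohol; the stereocentre is not touched.

Step 16
Reactants: 26 silyloxy ester
Product: 27 (2E,5S)-5-[(tert-butyldimethylsilyl)oxy]-3,7-dimethylocta-2,6-dien-1-ol
Conditions: iBu2AlH (2.2 equiv), CH2Cl2, −78 °C
Reagents that add atoms: none
Why: 1,2-reduction of the enoate to the allylic alcohol with the alkene geometry kept.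

Step 17
Reactants: 27 allylic alcohol
Product: 28 {[(4S,6E)-8-bromo-2,6-dimethylocta-2,6-dien-4-yl]oxy}(tert-butyl)dimethylsilane
Conditions: CBr4, PPh3, CH2Cl2, −20 °C
Reagents that add atoms: carbon tetrabromide, BrC(Br)(Br)Br
Why: Appel bromination of the primary allylic alcohol (SN2, no allylic transposition at low temperature).

Step 18
Reactants: 28 allylic bromide; 29 trimethyl(prop-1-yn-1-yl)silane
Product: 32 tert-butyl{[(4S,6E)-2,6-dimethylundeca-2,6-dien-10-yn-4-yl]oxy}dimethylsilane, via lithiated silylpropyne 30 (not isolated), via silyl enyne 31 (not isolated)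
Conditions: 29, nBuLi, THF, −78 °C; then 28, −78 to 0 °C; then K2CO3 (cat.), MeOH, 23 °C
Reagents that add atoms: none
Why: SN2 alkylation of the propargylic lithium reagent by the primary allylic bromide builds the 1,5-enyne, and methanolysis removes the alkynyl silyl group without touching the secondary silyl ether.

Step 19
Reactants: 32 terminal enyne
Product: 34 tert-butyl{[(4S,6E,10E)-11-iodo-2,6,10-trimethylundeca-2,6,10-trien-4-yl]oxy}dimethylsilane, via alkenylalane 33 (not isolated)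
Conditions: Me3Al (3 equiv), Cp2ZrCl2 (0.3 equiv), CH2Cl2, 0 to 23 °C; then I2, THF, −30 °C
Reagents that add atoms: trimethylaluminium, C[Al](C)C; iodine, II
Why: Negishi Zr-catalysed syn-carboalumination of the terminal alkyne and iodinolysis with retention give the (E)-2-methylalkenyl iodide.

Step 20
Reactants: 21 bicyclic vinyl diol; 34 (E)-alkenyl iodide
Product: 36 (4aS,5S,6S,8aS)-8a-(1-hydroxypropan-2-yl)-5,6-dimethyl-5-[(3E,7E,10S)-10-[(tert-butyldimethylsilyl)oxy]-4,8,12-trimethyltrideca-3,7,11-trien-1-yl]octahydro-2H-chromen-6-ol, via alkylborane 35 (not isolated)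
Conditions: 9-BBN dimer (excess), THF, 23 to 45 °C; then 34, Pd(dppf)Cl2 (8 mol %), AsPh3, aq. K3PO4, DMF, 23 °C
Reagents that add atoms: none
Why: B-alkyl Suzuki–Miyaura coupling: anti-Markovnikov hydroboration of the only alkene of 21, then sp3–sp2 coupling with retention of the iodide geometry; no stereocentre is touched.

Step 21
Reactants: 36 coupled bicyclic diol
Product: 38 (2Z)-2-[(2R,3S,4S)-4-hydroxy-2-(3-hydroxypropyl)-3,4-dimethyl-3-[(3E,7E,10S)-10-[(tert-butyldimethylsilyl)oxy]-4,8,12-trimethyltrideca-3,7,11-trien-1-yl]cyclohexylidene]propanal, via alkoxy aldehyde 37 (not isolated)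
Conditions: Dess–Martin periodinane, CH2Cl2, 0 °C; then DBU, 23 °C
Reagents that add atoms: none
Why: Dess–Martin oxidation of the only primary alcohol, then E1cB (retro-oxa-Michael) expulsion of the ring oxygen from C7, gives the tetrasubstituted enal and frees the hydroxypropyl arm; both C2 epimers converge, and the planar formyl group takes the position syn to the substituted C6 (less A(1,3) strain than methyl, and reversible oxa-Michael addition allows equilibration), giving the (Z)-enal.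

Step 22
Reactants: 38 silyl-protected (Z)-enal
Product: 39 (2Z)-2-[(2R,3S,4S)-4-hydroxy-3-[(3E,7E,10S)-10-hydroxy-4,8,12-trimethyltrideca-3,7,11-trien-1-yl]-2-(3-hydroxypropyl)-3,4-dimethylcyclohexylidene]propanal
Conditions: HF·pyridine, pyridine, THF, 0 °C
Reagents that add atoms: none
Why: buffered fluoride desilylation frees the C21 allylic alcohol without base-induced isomerisation of the enal.

Step 23
Reactants: 39 triol enal
Product: 40 (2Z)-2-[(2R,3S,4S)-3-[(3E,7E,10S)-10-[(2R)-3,3-dimethyloxiran-2-yl]-10-hydroxy-4,8-dimethyldeca-3,7-dien-1-yl]-4-hydroxy-2-(3-hydroxypropyl)-3,4-dimethylcyclohexylidene]propanal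
Conditions: Ti(OiPr)4 (0.3 equiv), tBuOOH (1.5 equiv), 4 Å MS, CH2Cl2, −20 °C
Reagents that add atoms: tert-butyl hydroperoxide, CC(C)(C)OO
Why: hydroxyl-directed epoxidation of the allylic alcohol only (the other trisubstituted alkenes lack an allylic hydroxyl and the enal is electron-poor); A(1,3) strain from the cis methyl on C23 holds the C21–H in the alkene plane, so oxygen is delivered syn to the hydroxyl to give the threo (21S,22R) epoxy alcohol.

## Compound list

TBS = tert-butyldimethylsilyl; 9-BBN = 9-borabicyclo[3.3.1]nonane.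

1 | 4-(TBS-oxy)butanal | O=CCCCO[Si](C)(C)C(C)(C)C | starting material
2 | tert-butyl[(5,5-dibromopent-4-en-1-yl)oxy]dimethylsilane | BrC(Br)=CCCCO[Si](C)(C)C(C)(C)C | intermediate
3 | (4-bromobut-1-yn-1-yl)trimethylsilane | BrCCC#C[Si](C)(C)C | starting material
4 | [4-(trimethylsilyl)but-3-yn-1-yl]zinc bromide | Br[Zn]CCC#C[Si](C)(C)C | intermediate (not isolated)
5 | {[(4Z)-5-bromo-9-(trimethylsilyl)non-4-en-8-yn-1-yl]oxy}(tert-butyl)dimethylsilane | CC(C)(C)[Si](C)(C)OCCC/C=C(\Br)/CCC#C[Si](C)(C)C | intermediate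
6 | prop-1-en-2-ylmagnesium bromide | CC(=C)[Mg]Br | starting material
7 | tert-butyldimethyl{[(4Z)-5-(prop-1-en-2-yl)-9-(trimethylsilyl)non-4-en-8-yn-1-yl]oxy}silane | CC(C)(C)[Si](C)(C)OCCC/C=C(\C(C)=C)/CCC#C[Si](C)(C)C | intermediate
8 | 9-{2-[(4Z)-1-(TBS-oxy)-9-(trimethylsilyl)non-4-en-8-yn-5-yl]propyl}-9-BBN, racemic | CC(C)(C)[Si](C)(C)OCCC/C=C(\C(C)CB1C2CCCC1CCC2)/CCC#C[Si](C)(C)C | intermediate (not isolated)
9 | 2-[(4Z)-1-(TBS-oxy)-9-(trimethylsilyl)non-4-en-8-yn-5-yl]propan-1-ol, racemic | CC(C)(C)[Si](C)(C)OCCC/C=C(\C(C)CO)/CCC#C[Si](C)(C)C | intermediate (not isolated)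
10 | 2-[(4Z)-1-(TBS-oxy)non-4-en-8-yn-5-yl]propan-1-ol, racemic | CC(C)(C)[Si](C)(C)OCCC/C=C(\C(C)CO)/CCC#C | intermediate
11 | (4Z)-1-(TBS-oxy)-5-[1-(TBS-oxy)propan-2-yl]non-4-en-8-yne, racemic | CC(C)(C)[Si](C)(C)OCCC/C=C(\C(C)CO[Si](C)(C)C(C)(C)C)/CCC#C | intermediate
12 | lithium acetylide of 11 (lithium on the alkyne terminus) | CC(C)(C)[Si](C)(C)OCCC/C=C(\C(C)CO[Si](C)(C)C(C)(C)C)/CCC#C[Li] | intermediate (not isolated)
13 | (6Z)-10-(TBS-oxy)-6-[1-(TBS-oxy)propan-2-yl]dec-6-en-2-yn-1-ol, racemic | CC(C)(C)[Si](C)(C)OCCC/C=C(\C(C)CO[Si](C)(C)C(C)(C)C)/CCC#CCO | intermediate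
14 | 4-methyl-2,5-dihydro-1,2-oxamagnesole carrying at C3 the (3Z)-7-(TBS-oxy)-3-[1-(TBS-oxy)propan-2-yl]hept-3-en-1-yl chain | CC(C)(C)[Si](C)(C)OCCC/C=C(\C(C)CO[Si](C)(C)C(C)(C)C)/CCC1=C(C)CO[Mg]1 | intermediate (not isolated)
15 | (2Z,6Z)-3-iodo-2-methyl-10-(TBS-oxy)-6-[1-(TBS-oxy)propan-2-yl]deca-2,6-dien-1-ol, racemic | CC(C)(C)[Si](C)(C)OCCC/C=C(\C(C)CO[Si](C)(C)C(C)(C)C)/CC/C(I)=C(\C)CO | intermediate
16 | (2E,6Z)-2,3-dimethyl-10-(TBS-oxy)-6-[1-(TBS-oxy)propan-2-yl]deca-2,6-dien-1-ol, racemic | CC(C)(C)[Si](C)(C)OCCC/C=C(\C(C)CO[Si](C)(C)C(C)(C)C)/CC/C(C)=C(\C)CO | intermediate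
17 | {(2S,3S)-2,3-dimethyl-3-[(3Z)-7-(TBS-oxy)-3-[1-(TBS-oxy)propan-2-yl]hept-3-en-1-yl]oxiran-2-yl}methanol, 1:1 at the propan-2-yl carbon | CC(C)(C)[Si](C)(C)OCCC/C=C(\C(C)CO[Si](C)(C)C(C)(C)C)/CC[C@]1(C)O[C@@]1(C)CO | intermediate
18 | (2R,3S)-2,3-dimethyl-3-[(3Z)-7-(TBS-oxy)-3-[1-(TBS-oxy)propan-2-yl]hept-3-en-1-yl]oxirane-2-carbaldehyde, 1:1 at the propan-2-yl carbon | CC(C)(C)[Si](C)(C)OCCC/C=C(\C(C)CO[Si](C)(C)C(C)(C)C)/CC[C@]1(C)O[C@@]1(C)C=O | intermediate (not isolated)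
19 | (2S,3S)-2-ethenyl-2,3-dimethyl-3-[(3Z)-7-(TBS-oxy)-3-[1-(TBS-oxy)propan-2-yl]hept-3-en-1-yl]oxirane, 1:1 at the propan-2-yl carbon | CC(C)(C)[Si](C)(C)OCCC/C=C(\C(C)CO[Si](C)(C)C(C)(C)C)/CC[C@]1(C)O[C@@]1(C)C=C | intermediate
20 | (4Z)-7-[(2S,3S)-3-ethenyl-2,3-dimethyloxiran-2-yl]-5-(1-hydroxypropan-2-yl)hept-4-en-1-ol, 1:1 at the propan-2-yl carbon | OCCC/C=C(\C(C)CO)/CC[C@]1(C)O[C@@]1(C)C=C | intermediate
21 | (4aS,5S,6S,8aS)-5-ethenyl-8a-(1-hydroxypropan-2-yl)-5,6-dimethyloctahydro-2H-chromen-6-ol (trans-fused), 1:1 at the propan-2-yl carbon | OCC(C)[C@]12CC[C@](C)(O)[C@@](C)(C=C)[C@@H]1CCCO2 | intermediate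
22 | methyl 3-methylbut-2-enoate | COC(=O)C=C(C)C | starting material
23 | tert-butyl[(1-methoxy-3-methylbuta-1,3-dien-1-yl)oxy]dimethylsilane (enol ether geometry not defined) | C=C(C)C=C(OC)O[Si](C)(C)C(C)(C)C | intermediate
24 | 3-methylbut-2-enal | CC(C)=CC=O | starting material
25 | methyl (2E,5S)-5-hydroxy-3,7-dimethylocta-2,6-dienoate | COC(=O)/C=C(\C)C[C@H](O)C=C(C)C | intermediate
26 | methyl (2E,5S)-3,7-dimethyl-5-(TBS-oxy)octa-2,6-dienoate | COC(=O)/C=C(\C)C[C@H](O[Si](C)(C)C(C)(C)C)C=C(C)C | intermediate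
27 | (2E,5S)-3,7-dimethyl-5-(TBS-oxy)octa-2,6-dien-1-ol | OC/C=C(\C)C[C@H](O[Si](C)(C)C(C)(C)C)C=C(C)C | intermediate
28 | {[(4S,6E)-8-bromo-2,6-dimethylocta-2,6-dien-4-yl]oxy}(tert-butyl)dimethylsilane | BrC/C=C(\C)C[C@H](O[Si](C)(C)C(C)(C)C)C=C(C)C | intermediate
29 | trimethyl(prop-1-yn-1-yl)silane | CC#C[Si](C)(C)C | starting material
30 | [3-(trimethylsilyl)prop-2-yn-1-yl]lithium | [Li]CC#C[Si](C)(C)C | intermediate (not isolated)
31 | tert-butyl{[(4S,6E)-2,6-dimethyl-11-(trimethylsilyl)undeca-2,6-dien-10-yn-4-yl]oxy}dimethylsilane | C[Si](C)(C)C#CCC/C=C(\C)C[C@H](O[Si](C)(C)C(C)(C)C)C=C(C)C | intermediate (not isolated)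
32 | tert-butyl{[(4S,6E)-2,6-dimethylundeca-2,6-dien-10-yn-4-yl]oxy}dimethylsilane | C#CCC/C=C(\C)C[C@H](O[Si](C)(C)C(C)(C)C)C=C(C)C | intermediate
33 | dimethyl[(1E,5E,8S)-2,6,10-trimethyl-8-(TBS-oxy)undeca-1,5,9-trien-1-yl]alumane | C[Al](C)/C=C(\C)CC/C=C(\C)C[C@H](O[Si](C)(C)C(C)(C)C)C=C(C)C | intermediate (not isolated)
34 | tert-butyl{[(4S,6E,10E)-11-iodo-2,6,10-trimethylundeca-2,6,10-trien-4-yl]oxy}dimethylsilane | I/C=C(\C)CC/C=C(\C)C[C@H](O[Si](C)(C)C(C)(C)C)C=C(C)C | intermediate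
35 | 9-BBN adduct of 21: boron on the terminal carbon of the former vinyl group (B–CH2CH2–C5 of the chromane) | OCC(C)[C@]12CC[C@](C)(O)[C@@](C)(CCB3C4CCCC3CCC4)[C@@H]1CCCO2 | intermediate (not isolated)
36 | (4aS,5S,6S,8aS)-8a-(1-hydroxypropan-2-yl)-5,6-dimethyl-5-[(3E,7E,10S)-4,8,12-trimethyl-10-(TBS-oxy)trideca-3,7,11-trien-1-yl]octahydro-2H-chromen-6-ol, 1:1 at the propan-2-yl carbon | OCC(C)[C@]12CC[C@](C)(O)[C@@](C)(CC/C=C(\C)CC/C=C(\C)C[C@H](O[Si](C)(C)C(C)(C)C)C=C(C)C)[C@@H]1CCCO2 | intermediate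
37 | 2-[(4aS,5S,6S,8aS)-6-hydroxy-5,6-dimethyl-5-[(3E,7E,10S)-4,8,12-trimethyl-10-(TBS-oxy)trideca-3,7,11-trien-1-yl]octahydro-2H-chromen-8a-yl]propanal, 1:1 at C2 | O=CC(C)[C@]12CC[C@](C)(O)[C@@](C)(CC/C=C(\C)CC/C=C(\C)C[C@H](O[Si](C)(C)C(C)(C)C)C=C(C)C)[C@@H]1CCCO2 | intermediate (not isolated)
38 | (2Z)-2-[(2R,3S,4S)-4-hydroxy-2-(3-hydroxypropyl)-3,4-dimethyl-3-[(3E,7E,10S)-4,8,12-trimethyl-10-(TBS-oxy)trideca-3,7,11-trien-1-yl]cyclohexylidene]propanal | C/C(C=O)=C1\CC[C@](C)(O)[C@@](C)(CC/C=C(\C)CC/C=C(\C)C[C@H](O[Si](C)(C)C(C)(C)C)C=C(C)C)[C@@H]1CCCO | intermediate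
39 | (2Z)-2-[(2R,3S,4S)-4-hydroxy-3-[(3E,7E,10S)-10-hydroxy-4,8,12-trimethyltrideca-3,7,11-trien-1-yl]-2-(3-hydroxypropyl)-3,4-dimethylcyclohexylidene]propanal | C/C(C=O)=C1\CC[C@](C)(O)[C@@](C)(CC/C=C(\C)CC/C=C(\C)C[C@H](O)C=C(C)C)[C@@H]1CCCO | intermediate
40 | (2Z)-2-[(2R,3S,4S)-3-[(3E,7E,10S)-10-[(2R)-3,3-dimethyloxiran-2-yl]-10-hydroxy-4,8-dimethyldeca-3,7-dien-1-yl]-4-hydroxy-2-(3-hydroxypropyl)-3,4-dimethylcyclohexylidene]propanal (CNP0161066.1) | C/C(C=O)=C1\CC[C@](C)(O)[C@@](C)(CC/C=C(\C)CC/C=C(\C)C[C@H](O)[C@H]2OC2(C)C)[C@@H]1CCCO | target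

## Step count and weak points

Total steps: 23. Longest linear sequence: 16 (steps 1–12, then 20–23); the side chain (steps 13–19) is a 7-step branch.

The three steps most likely to fail:

Step 12 (bicyclisation). The tetrasubstituted vinyl epoxide may undergo a 1,2-shift to a ketone, or lose stereochemical fidelity at C11 through a long-lived allyl cation, before the alkene attacks. The fallback sets out from 17 and avoids the allyl cation. Treating 17 with Sc(OTf)3 (10 mol %) in CH2Cl2 at −40 °C lets the chelated 2,3-epoxy alcohol be opened at C11 by the alkene in an SN2-like way, while the C3 silyl ether oxygen closes the tetrahydropyran and loses its silyl group on work-up; this gives the bicyclic mono-silyl ether diol F1. Dess–Martin oxidation of its neopentyl primary alcohol gives the hydroxy aldehyde F2, Ph3P=CH2 converts it to the silyl-protected vinyl compound F3, and Bu4NF removes the last silyl group, returning to the route at 21.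

Step 21 (oxidation and ring opening). The tetrasubstituted enal may form as an E/Z mixture, and DBU may epimerise C6 through the dienolate. The fallback sets out from 36 and uses a cyano group as the small substituent. TEMPO (cat.), PhI(OAc)2 and NH4OAc oxidise the primary alcohol directly to the alkoxy nitrile F4. KN(SiMe3)2 in THF at −78 °C opens the tetrahydropyran by E1cB to the (Z)-unsaturated nitrile F5, where the linear cyano group takes the position syn to C6 much more decisively than formyl. iBu2AlH in toluene at −78 °C and mild hydrolysis of the aldimine return to the route at 38.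

Step 23 (last-step directed epoxidation). The metal-peroxide reaction runs on the fully unveiled enal triol: three hydroxyls can sequester titanium, the aldehyde can be oxidised, and a minor erythro isomer cannot be removed at a later stage. The fallback sets out from 36 and moves the epoxidation ahead of the enal. Bu4NF gives the tetrahydropyran triol F6; Ti(OiPr)4/tBuOOH epoxidises its allylic alcohol to the epoxy triol F7, where diastereomers can still be separated. TEMPO (cat.)/PhI(OAc)2 oxidises only the primary alcohol to the epoxy aldehyde F8, and DBU opens the tetrahydropyran to arrive at 40.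

Further compounds
F1 | step 12 | (4aS,5R,6S,8aS)-5-(hydroxymethyl)-5,6-dimethyl-8a-[1-(TBS-oxy)propan-2-yl]octahydro-2H-chromen-6-ol | CC(C)(C)[Si](C)(C)OCC(C)[C@]12CC[C@](C)(O)[C@@](C)(CO)[C@@H]1CCCO2
F2 | step 12 | (4aS,5S,6S,8aS)-6-hydroxy-5,6-dimethyl-8a-[1-(TBS-oxy)propan-2-yl]octahydro-2H-chromene-5-carbaldehyde | CC(C)(C)[Si](C)(C)OCC(C)[C@]12CC[C@](C)(O)[C@@](C)(C=O)[C@@H]1CCCO2
F3 | step 12 | (4aS,5S,6S,8aS)-5-ethenyl-5,6-dimethyl-8a-[1-(TBS-oxy)propan-2-yl]octahydro-2H-chromen-6-ol | CC(C)(C)[Si](C)(C)OCC(C)[C@]12CC[C@](C)(O)[C@@](C)(C=C)[C@@H]1CCCO2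
F4 | step 21 | 2-[(4aS,5S,6S,8aS)-6-hydroxy-5,6-dimethyl-5-[(3E,7E,10S)-4,8,12-trimethyl-10-(TBS-oxy)trideca-3,7,11-trien-1-yl]octahydro-2H-chromen-8a-yl]propanenitrile | N#CC(C)[C@]12CC[C@](C)(O)[C@@](C)(CC/C=C(\C)CC/C=C(\C)C[C@H](O[Si](C)(C)C(C)(C)C)C=C(C)C)[C@@H]1CCCO2
F5 | step 21 | (2Z)-2-[(2R,3S,4S)-4-hydroxy-2-(3-hydroxypropyl)-3,4-dimethyl-3-[(3E,7E,10S)-4,8,12-trimethyl-10-(TBS-oxy)trideca-3,7,11-trien-1-yl]cyclohexylidene]propanenitrile | C/C(C#N)=C1\CC[C@](C)(O)[C@@](C)(CC/C=C(\C)CC/C=C(\C)C[C@H](O[Si](C)(C)C(C)(C)C)C=C(C)C)[C@@H]1CCCO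
F6 | step 23 | (4aS,5S,6S,8aS)-5-[(3E,7E,10S)-10-hydroxy-4,8,12-trimethyltrideca-3,7,11-trien-1-yl]-8a-(1-hydroxypropan-2-yl)-5,6-dimethyloctahydro-2H-chromen-6-ol | OCC(C)[C@]12CC[C@](C)(O)[C@@](C)(CC/C=C(\C)CC/C=C(\C)C[C@H](O)C=C(C)C)[C@@H]1CCCO2
F7 | step 23 | (4aS,5S,6S,8aS)-5-[(3E,7E,10S)-10-[(2R)-3,3-dimethyloxiran-2-yl]-10-hydroxy-4,8-dimethyldeca-3,7-dien-1-yl]-8a-(1-hydroxypropan-2-yl)-5,6-dimethyloctahydro-2H-chromen-6-ol | OCC(C)[C@]12CC[C@](C)(O)[C@@](C)(CC/C=C(\C)CC/C=C(\C)C[C@H](O)[C@H]3OC3(C)C)[C@@H]1CCCO2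
F8 | step 23 | 2-[(4aS,5S,6S,8aS)-5-[(3E,7E,10S)-10-[(2R)-3,3-dimethyloxiran-2-yl]-10-hydroxy-4,8-dimethyldeca-3,7-dien-1-yl]-6-hydroxy-5,6-dimethyloctahydro-2H-chromen-8a-yl]propanal | O=CC(C)[C@]12CC[C@](C)(O)[C@@](C)(CC/C=C(\C)CC/C=C(\C)C[C@H](O)[C@H]3OC3(C)C)[C@@H]1CCCO2
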